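The ratio of the two enzyme charges, 11.0, was where I began: at equal rate per enzyme, a flask charged with 3.0 µM needs that many times longer to reach 20% conversion.

| setting | south | west | flask |
|---|---|---|---|
| substrate | 0.025 M | 0.10 M | 0.050 M |
| enzyme | 33 µM | 33 µM | 33 µM |
| added ligand | 0.15 mM | 0.15 mM | 0.15 mM |
| remark | run made earlier | run made earlier |  |

| run | time / min | target / % | substrate / % |
|---|---|---|---|
| south | 6.00 | 53 | 46 |
| south | 10.0 | 66 | 33 |
| south | 20.0 | 83 | 13 |
| south | 30.0 | 90 | 12 |
| south | 50.0 | 92 | 6 |
| south | 80.0 | 99 | 3 |
| west | 12.0 | 50 | 54 |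
| west | 25.0 | 79 | 20 |
| west | 40.0 | 92 | 9 |
| west | 50.0 | 92 | 8 |
| west | 60.0 | 97 | 5 |
| west | 80.0 | 100 | 0 |

(readings scatter by 1.5 percentage points)

- factor on the rate of making target when 20% of the substrate are converted if enzyme is charged twice over
- factor on the rate when 20% of the substrate are converted if enzyme is charged at 3.0 µM instead

If enzyme stayed whole, or lost activity with conversion and not with time, the ratio was 0.0909, my upper bound. For the lower bound I supposed that enzyme is lost with time. The south run's first reading gave a pseudo-first-order constant of 0.129 min⁻¹. The west run, passing through similar substrate concentrations much later, gave 0.0532 min⁻¹. Their gap defines the loss clock λ, the share of working enzyme lost per minute, here read as 0.0301 min⁻¹.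

Let τ be the loss-free time to 20% in the flask, which I put at 2.74 min for 33 µM. The share still working is then f = 1 − λτ, or 0.918 at this charge and 0.0933 with τ stretched. That put the lower bound at 0.00924. A small f is a difference of near-equal numbers, so I stopped there and committed to the geometric middle, 0.0290.

The forecast said 0.091, within 0.04 to 0.2, and 2 for doubling, after noting “product inhibition or slow enzyme loss”; its ratio sits on my upper bound.

The flask gave 0.0341 for the ratio, less than my upper bound and more than my lower bound, and 2.07 for doubling.

    substrate + enzyme → target + enzyme, rate k1*[substrate]^1.5*[enzyme]/(1 + ([substrate]/Kh1)^1.5) (22.0 mM, k = 49800 M⁻¹·⁵ min⁻¹)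
    enzyme + added ligand ⇌ idle complex (K = 1.10 × 10⁵ M⁻¹, k = 164 M⁻¹ min⁻¹)

In the flask after 10.0 min, idle complex held 21.2% of the enzyme, where λ reckons 26.0%. With enzyme charged twice over in the flask, τ falls to 1.37 min and f gives a reckoned factor of 2.09.

The readings were generated by integration with made-up constants, noise included.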